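The earlier runs and the new flask stem from a simulated flask with constants of no real substance; the scatter is artificial.

At early times the blue run, a closed flask of 46 mM starting material with 4.6 mM protic impurity, already misses something: at 1.00 h target and starting material together read 89.0%, so about 11.0% of the charge has gone elsewhere. The impurity's charge comes to 10.0% of the starting material, and I call this share the toll: the part of the starting material that the protic impurity can take, one for one, if it is consumed to the last.

| flask | starting material | reagent | protic impurity | free catalyst | remark | time |
|---|---|---|---|---|---|---|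
| blue | 46 mM | 1 equiv | 4.6 mM | 0.5 mol% | run made earlier |  |
| ochre | 64 mM | 1 equiv | 4.6 mM | 0.5 mol% | run made earlier |  |
| grey | 100 mM | 1 equiv | 4.6 mM | 0.5 mol% | run made earlier |  |
| violet | 46 mM | 1 equiv | 4.6 mM | 1 mol% | run made earlier |  |
| ash | 46 mM | 1.00 equiv | 4.60 mM | 0.5 mol% | a tube with plug flow, the mixed feed as stated, residence time 20 h | 20 h |
| maple | 46 mM | 1.00 equiv | 4.60 mM | 0.5 mol% | one stirred flow tank at steady state, fed with the mixture as stated, mean residence time 20 h |  |
| cedar | 46 mM (fed, over 16.0 h) | 1.00 equiv | 4.60 mM | 0.5 mol% | a stirred flask in which starting material is dosed at a steady rate over 16.0 h without added volume, worked up at 20 h | 20 h |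
| elm | 46 mM | 1.00 equiv | 4.60 mM | 0.5 mol% | a closed flask charged with all of it at once and left for 20 h | 20 h |

- blue (time / h: target / %, starting material / %): 1.00: 61.4, 27.6; 1.33: 73.0, 16.9; 2.00: 86.7, 3.0; 3.00: 87.1, 0.2; 5.00: 89.7, 0.3; 8.00: 88.4, 0.5; 12.0: 90.0, 0.3
- ochre (time / h: target / %, starting material / %): 2.50: 94.5, 0; 5.00: 91.9, 0.1; 6.00: 93.5, 0; 10.0: 93.2, 0; 12.0: 93.8, 0; 15.0: 93.9, 1.1
- grey (time / h: target / %, starting material / %): 2.50: 95.3, 0; 5.00: 95.4, 0; 6.00: 95.2, 0; 10.0: 95.3, 0; 12.0: 94.8, 0; 15.0: 95.8, 0.4
- violet (time / h: target / %, starting material / %): 3.00: 89.8, 0.9; 6.00: 89.5, 1.4; 10.0: 91.9, 0; 12.0: 90.2, 0.1; 15.0: 89.6, 0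

(scatter of a reading: 1 percentage point)

1. the set-up with the highest amount of target at the outlet or at the end, in percent of the starting material put in ("none" if the first two lie within 2 percentage points) (ash / maple / cedar / elm / none)
2. amount of target at the outlet or at the end, in percent of the starting material put in, ash
3. amount of target at the outlet or at the end, in percent of the starting material put in, maple
4. amount of target at the outlet or at the end, in percent of the starting material put in, cedar
5. amount of target at the outlet or at the end, in percent of the starting material put in, elm

- the stated concentrations are those of everything mixed, before any reaction; amounts are the same in each set-up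
- reactions considered so far: starting material + catalyst intermediate A -> catalyst intermediate B; catalyst intermediate B -> free catalyst + target; starting material + protic impurity -> quenched substrate; reagent + free catalyst <-> catalyst intermediate A
- the feed brings no volume worth counting
- the earlier runs were made in a closed, stirred flask

I test the toll on the other runs: one minus the toll gives 92.8% for ochre, which reads 93.2% at 10.0 h, and 95.4% for grey, which reads 95.3% at 10.0 h. The violet run, with twice the catalyst of blue, still reads 89.6% at 15.0 h. Blue has 0.2% starting material left at 3.00 h, so for elm, charged at once, and for ash, whose plug-flow slices each live the same 20 h, I commit to 90.0%.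

The weak link is cedar, where the toll is paid in full only if the impurity meets enough starting material. Blue's starting material falls by about 11.3 mM h⁻¹ on average between 1.00 h and 2.00 h, and cedar's feed of 2.88 mM h⁻¹ is about a quarter of that. So I expect cedar's starting material to stay low, below the average near 29.3 mM through blue's first hour, though these readings give me no level to reckon with. The impurity can take the toll and not beyond it, so I reforge the link and put cedar on the line or somewhat above it.

The forecast says “the impurity quenches its stoichiometric share quickly and completely” and gives 90% for ash, 88.9% for maple, 90.4% for cedar, 90% for elm, and none as the best.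

The simulation gives 90.0% for ash, 90.9% for maple, 91.8% for cedar, 90.0% for elm, and none as the best.

    starting material + catalyst intermediate A → catalyst intermediate B (k = 130 M⁻¹ s⁻¹)
    catalyst intermediate B → free catalyst + target (k = 0.0940 s⁻¹)
    starting material + protic impurity → quenched substrate (k = 0.390 M⁻¹ s⁻¹)
    reagent + free catalyst ⇌ catalyst intermediate A (K = 37.0 M⁻¹, k = 1.90 M⁻¹ s⁻¹)

Elm ends with 10.0% quenched substrate, the full toll, while cedar ends with 8.24% and 17.6% of its impurity unspent, which puts cedar 1.8 percentage points above elm against a margin of 2 points. The neighbouring dosed flask takes 110 mM of starting material with the same 4.60 mM impurity, so its toll is 4.18% and its line 95.8%. That flask ends with 3.02% quenched substrate, 28% of its impurity unspent, and 97.0% target.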